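**Assumption (one line):** the target is the trans-(1S,2R) diol. I assume the chiral acid antipode that gives this enantiomer is found by screening, since both antipodes are accessible.

## Retrosynthetic overview
1. The target diol comes from DIBAL reduction of the trans-1-aryl-1,2-dihydronaphthalene-2,3-diester **7**.
2. Diester **7** comes from a single enantioselective cycloisomerisation of the achiral, symmetric bis(guaiacylidene)succinate **6**. One phenol ring is transiently dearomatised to a p-quinone methide by protonation at C2 (target numbering). The other arene then closes the ring onto it. This forms the only new ring and both stereocentres at once, and it breaks the symmetry of **6**.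
3. Diene **6** comes from two Stobbe-type condensations of dimethyl succinate with two vanillin units. The two aromatic rings and all carbons come from vanillin and succinate. Ring formation happens only in the key step.

## Forward route

**Step 1**
Reactants: **1** vanillin; **2** dimethyl succinate (2.5 equiv)
Product: **3** (E)-4-(4-hydroxy-3-methoxyphenyl)-3-(methoxycarbonyl)but-3-enoic acid
Conditions: KOtBu (3 equiv), tBuOH, reflux, 12 h; then H3O+
Reagents that add atoms: none
Why: Stobbe condensation (aldol, γ-lactonisation, E1cB ring opening) gives the E-arylidene half-ester. The extra base covers the phenol, and excess succinate suppresses bis-condensation.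

**Step 2**
Reactants: **3**
Product: **4** dimethyl (E)-2-(4-hydroxy-3-methoxybenzylidene)succinate
Conditions: TMSCHN2, MeOH/PhMe, 0 °C to rt, 1 h
Reagents that add atoms: trimethylsilyldiazomethane, C[Si](C)(C)C=[N+]=[N-] (adds CH3 to the carboxylate)
Why: TMSCHN2 methylates the carboxylic acid selectively, and the phenol (pKa ~10) is untouched without an amine base. This restores the diester, whose C2–H2 is acidic enough for the next condensation.

**Step 3**
Reactants: **4**; **1** vanillin (1.1 equiv)
Product: **5** (2E,3E)-2,3-bis[(4-hydroxy-3-methoxyphenyl)methylidene]-4-methoxy-4-oxobutanoic acid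
Conditions: KOtBu (3.5 equiv), tBuOH, reflux, 16 h; then H3O+
Reagents that add atoms: none
Why: a second Stobbe condensation at the other CH2. The E1cB step gives the thermodynamic E,E-diene, with each aryl trans to its carboxyl group and cis to the C2–C3 bond. This U-shaped geometry is what the ring closure needs. The lactonised ester ends up as the free acid.

**Step 4**
Reactants: **5**
Product: **6** dimethyl (2E,3E)-2,3-bis[(4-hydroxy-3-methoxyphenyl)methylidene]succinate
Conditions: TMSCHN2, MeOH/PhMe, 0 °C, 1 h
Reagents that add atoms: TMSCHN2, C[Si](C)(C)C=[N+]=[N-] (adds CH3)
Why: mild, non-acidic esterification. Strong acid and heat are avoided so that no racemic cyclisation occurs before the key step. The product is the achiral C2-symmetric substrate.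

**Step 5 (key step)**
Reactants: **6**
Product: **7** dimethyl (1S,2R)-7-hydroxy-1-(4-hydroxy-3-methoxyphenyl)-6-methoxy-1,2-dihydronaphthalene-2,3-dicarboxylate
Conditions: chiral imidodiphosphorimidate or N-triflylphosphoramide Brønsted acid (10 mol%), PhCF3, 60–80 °C, 48 h, Ar, dark
Reagents that add atoms: none (isomerisation)
Why: enantioselective desymmetrising cycloisomerisation with trans-1,2 selectivity. The new C1 centre is set by half-chair ring closure, trans to C2.
Proposed new method: the chiral acid protonates one p-hydroxystyrene half at C2, with loss of the phenol proton, giving the p-quinone methide (a dearomatised ring). The chiral conjugate base holds this ion pair and sets the configuration at C2. The other guaiacyl ring then attacks the quinone methide terminus (C1) through its position para to OMe. This is an intramolecular 1,6-Friedel–Crafts closure, 6-endo, of a U-shaped diene, and it rearomatises both rings and creates C1. The trans arrangement of the 1-aryl and 2-ester groups arises in the half-chair transition state. The closest known chemistry is the acid-mediated 8–8′ cyclisation of ferulate dehydrodimers via quinone methides, the 6π-type cyclisation of 2,3-dibenzylidenesuccinates, and chiral phosphoric acid-catalysed 1,6-additions to p-quinone methides.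

**Step 6**
Reactants: **7**
Product: **8** target, (1S,2R)-7-hydroxy-1-(4-hydroxy-3-methoxyphenyl)-6-methoxy-2,3-bis(hydroxymethyl)-1,2-dihydronaphthalene
Conditions: DIBAL-H (8 equiv), CH2Cl2, −78 °C to 0 °C, 3 h; Rochelle salt work-up
Reagents that add atoms: none (hydride only)
Why: DIBAL reduces both esters 1,2 to the primary alcohols. The excess covers the two phenols, which are carried as aluminium phenoxides. The trisubstituted styrenic C3=C4 is not reduced. No strong base is present and the temperature stays ≤0 °C, so the C2 centre adjacent to the ester is not epimerised.

## Checks
- **Target match:** the final product has both guaiacyl rings (4-OH, 3-OMe on the pendant ring; 7-OH, 6-OMe on the fused ring), the C3=C4 alkene, and CH2OH at C2 and C3. Configuration is 1S,2R, trans.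
- **Atom balance:** steps 1–6 give C13H14O6, C14H16O6, C21H20O8, C22H22O8, C22H22O8 (isomer) and C20H22O6, which matches the target SMILES.
- **Stereocentres:** both are set in step 5 only. Step 6 does not touch them.
- **Groups and protecting groups:** no protecting groups are used. The free phenols are required for the p-quinone methide pathway in step 5 and are tolerated by all other steps.

## Compound list
| # | Name | SMILES | Role |
|---|---|---|---|
| 1 | vanillin | COc1cc(C=O)ccc1O | starting material |
| 2 | dimethyl succinate | COC(=O)CCC(=O)OC | starting material |
| 3 | (E)-4-(4-hydroxy-3-methoxyphenyl)-3-(methoxycarbonyl)but-3-enoic acid | OC(=O)C/C(C(=O)OC)=C\c1ccc(O)c(OC)c1 | intermediate |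
| 4 | dimethyl (E)-2-(4-hydroxy-3-methoxybenzylidene)succinate | COC(=O)C/C(C(=O)OC)=C\c1ccc(O)c(OC)c1 | intermediate |
| 5 | (2E,3E)-2,3-bis[(4-hydroxy-3-methoxyphenyl)methylidene]-4-methoxy-4-oxobutanoic acid | COC(=O)/C(=C/c1ccc(O)c(OC)c1)/C(=C\c1ccc(O)c(OC)c1)C(=O)O | intermediate |
| 6 | dimethyl (2E,3E)-2,3-bis[(4-hydroxy-3-methoxyphenyl)methylidene]succinate | COC(=O)/C(=C/c1ccc(O)c(OC)c1)/C(=C\c1ccc(O)c(OC)c1)C(=O)OC | intermediate |
| 7 | dimethyl (1S,2R)-7-hydroxy-1-(4-hydroxy-3-methoxyphenyl)-6-methoxy-1,2-dihydronaphthalene-2,3-dicarboxylate | COc1cc([C@H]2c3cc(O)c(OC)cc3C=C(C(=O)OC)[C@@H]2C(=O)OC)ccc1O | intermediate |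
| 8 | target diol (CID10473569) | COc1cc([C@H]2c3cc(O)c(OC)cc3C=C(CO)[C@@H]2CO)ccc1O | target |

**Total steps:** 6. **Longest linear sequence:** 6 (vanillin → 3 → 4 → 5 → 6 → 7 → 8).

## Three steps most likely to fail
1. **Step 5, the enantioselective protonative cycloisomerisation.** The ester-bearing diene may be too weakly basic, or the background racemic reaction may win.
   - Fallback: change to oxidative 8–8′ coupling of methyl ferulate (Ag2O, or laccase/H2O2) to give racemic dimethyl 8–8′-cyclic dehydrodiferulate, which is diester **7**. Resolve it by chiral-phase HPLC, then carry out step 6.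
2. **Step 3, the second Stobbe condensation with free-phenol vanillin.** The phenoxide-deactivated aldehyde may give low yield or E/Z mixtures.
   - Fallback: build diene **6** by reductive homocoupling (Cu or Ni) of methyl (Z)-α-bromoferulate, made from methyl ferulate by bromination and dehydrobromination.
3. **Step 6, the DIBAL reduction.** It may cause partial epimerisation at C2 or conjugate reduction of the diester.
   - Fallback: protect the two phenols as TBS ethers, reduce the diester with LiAlH4 at −20 °C, and remove the TBS groups with TBAF.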